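**Retrosynthetic overview**
1. The target is cut at C8–C9: an epoxy aldehyde (C8 as CHO) is joined to (E)-4-iodo-2-methylbut-3-en-2-ol by Nozaki–Hiyama–Kishi coupling and C8 is then oxidised. The C7/C14 spiro-oxirane comes from a Sharpless epoxidation of the 2-substituted allylic alcohol made by SeO2 oxidation of an isopropenyl group.
2. The C2 ketone and C3–C4 oxirane come from a 2-silyloxy-3-methylidene cyclohexane (oxidation, exo-to-endo alkene shift, Luche reduction, hydroxyl-directed epoxidation, reoxidation). The ester comes from acylation of C1–OH.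
3. Feature: in ring A (C1–C6) the C1 oxygen is trans to the C6 carbon substituent, whose first atom C7 is 1,1-disubstituted, and C1 is flanked by the C2 oxygen and the C3 carbon branch. This isopulegol pattern is opened at C1–C6 by a carbonyl-ene disconnection to an acyclic 2-silyloxy-3-methylidene aldehyde.
4. The aldehyde comes from nerol: Sharpless epoxidation sets C2, and Et2Al(TMP) opening of the Z-derived epoxide gives the methylidene.
5. Ring order: carbocycle A (step 7), then the C3–C4 oxirane (step 13), then the C7–C14 spiro-oxirane (step 16).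

Key step: step 7

Remark on locants: ring C1 (acyloxy CH), C2 (ketone), C3 (methyl-bearing oxirane carbon), C4 (oxirane CH), C5 (CH2), C6 (CH); side chain C7 (spiro carbon), C14 (its CH2), C8 (enone carbonyl), C9, C10, C11 (carbinol). These locants, not systematic numbering, are used in the names of the ring compounds.

**Step 1**
Reactants: 1 nerol
Product: 2 [(2R,3S)-3-methyl-3-(4-methylpent-3-en-1-yl)oxiran-2-yl]methanol
Conditions: Ti(OiPr)4 (cat.), D-(−)-diethyl tartrate (cat.), tBuOOH, 4 Å MS, CH2Cl2, −20 °C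
Reagents that add atoms: tert-butyl hydroperoxide, CC(C)(C)OO
Why: Sharpless asymmetric epoxidation touches only the allylic alkene, and the D-(−)-tartrate ligand should deliver oxygen to the face that gives the (2R,3S) epoxide, which fixes the later ring C2.

**Step 2**
Reactants: 2 [(2R,3S)-3-methyl-3-(4-methylpent-3-en-1-yl)oxiran-2-yl]methanol
Product: 3 tert-butyldimethylsilyl ether of 2
Conditions: TBSCl, imidazole, DMF, 0 °C to rt
Reagents that add atoms: tert-butyldimethylsilyl chloride, CC(C)(C)[Si](C)(C)Cl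
Why: Silyl ether formation under imidazole conditions is too weakly basic for Payne rearrangement and masks the primary hydroxyl before the aluminium amide step.

**Step 3**
Reactants: 3 tert-butyldimethylsilyl ether of 2
Product: 4 (2S)-1-(tert-butyldimethylsilyloxy)-7-methyl-3-methylideneoct-6-en-2-ol
Conditions: Et2Al(TMP) [from 2,2,6,6-tetramethylpiperidine, n-BuLi, Et2AlCl], toluene, 0 °C
Reagents that add atoms: none
Why: In this Yamamoto epoxide-to-allylic-alcohol isomerisation the aluminium amide binds the oxirane oxygen and removes a syn proton from the C3 methyl group, which in the Z-derived epoxide lies cis to the C2 hydrogen and is the less hindered β-position, so the tertiary C–O bond breaks and the C2 carbinol keeps its configuration.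

**Step 4**
Reactants: 4 (2S)-1-(tert-butyldimethylsilyloxy)-7-methyl-3-methylideneoct-6-en-2-ol
Product: 5 (2S)-1,2-bis(tert-butyldimethylsilyloxy)-7-methyl-3-methylideneoct-6-ene
Conditions: TBSOTf, 2,6-lutidine, CH2Cl2, −78 to 0 °C
Reagents that add atoms: tert-butyldimethylsilyl triflate, CC(C)(C)[Si](C)(C)OS(=O)(=O)C(F)(F)F
Why: Silylation with the silyl triflate covers the secondary allylic hydroxyl with a bulky, poorly chelating group that later directs the ring closure.

**Step 5**
Reactants: 5 (2S)-1,2-bis(tert-butyldimethylsilyloxy)-7-methyl-3-methylideneoct-6-ene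
Product: 6 (2S)-2-(tert-butyldimethylsilyloxy)-7-methyl-3-methylideneoct-6-en-1-ol
Conditions: HF·pyridine, pyridine, THF, 0 °C
Reagents that add atoms: none
Why: Selective desilylation relies on the much faster cleavage of a primary than of a secondary silyl ether by buffered HF·pyridine.

**Step 6**
Reactants: 6 (2S)-2-(tert-butyldimethylsilyloxy)-7-methyl-3-methylideneoct-6-en-1-ol
Product: 7 (2S)-2-(tert-butyldimethylsilyloxy)-7-methyl-3-methylideneoct-6-enal
Conditions: Dess–Martin periodinane, NaHCO3, CH2Cl2, 0 °C; used crude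
Reagents that add atoms: none
Why: Dess–Martin oxidation under buffered, base-free conditions should give the α-silyloxy aldehyde without epimerising C2 or moving the methylidene into conjugation.

**Step 7**
Reactants: 7 (2S)-2-(tert-butyldimethylsilyloxy)-7-methyl-3-methylideneoct-6-enal
Product: 8 (1S,2S,6S)-2-(tert-butyldimethylsilyloxy)-3-methylidene-6-(prop-1-en-2-yl)cyclohexan-1-ol
Conditions: Me2AlCl, CH2Cl2, −78 to −40 °C
Reagents that add atoms: none
Why: Me2AlCl binds the aldehyde oxygen and a type 1 intramolecular carbonyl-ene reaction follows, in which C1 bonds to C6 of the trisubstituted alkene while an allylic hydrogen of a C7 methyl group passes to oxygen in a concerted, asynchronous transition state, the aluminium alkoxide then losing methane so that no free acid is present. The closest known reaction is the Lewis-acid cyclisation of citronellal to isopulegol, of which 7 is the 2-silyloxy-3-methylidene analogue. Ring A closes as a six-membered carbocycle through a chair in which the alkene carbon C6 joins the ring and C7 stays outside it (exo mode with respect to the alkene). The C2 silyloxy group should sit equatorial and antiperiplanar to the forming C1–C6 bond (Felkin–Anh alignment), with the aluminium-bound oxygen and the emerging isopropenyl group also equatorial, so the single C2 centre sets C1 (oxygen trans to the C2 oxygen) and C6 (carbon trans to the C1 oxygen). The step needs chemoselectivity for the C6=C7 alkene over the C3 methylidene, which cannot reach C1 in a ring of workable size, and it needs the β,γ-unsaturated α-silyloxy aldehyde to survive, which the low temperature and the proton-scavenging methyl–aluminium bonds should secure.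

**Step 8**
Reactants: 8 (1S,2S,6S)-2-(tert-butyldimethylsilyloxy)-3-methylidene-6-(prop-1-en-2-yl)cyclohexan-1-ol; 9 isovaleric anhydride
Product: 10 (1S,2S,6S)-2-(tert-butyldimethylsilyloxy)-3-methylidene-6-(prop-1-en-2-yl)cyclohexyl 3-methylbutanoate
Conditions: Et3N, DMAP (cat.), CH2Cl2, rt
Reagents that add atoms: none
Why: DMAP-catalysed acyl transfer esterifies the only free hydroxyl and installs the target ester early, where it also serves as the C1 protecting group.

**Step 9**
Reactants: 10 (1S,2S,6S)-2-(tert-butyldimethylsilyloxy)-3-methylidene-6-(prop-1-en-2-yl)cyclohexyl 3-methylbutanoate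
Product: 11 (1S,2S,6S)-2-hydroxy-3-methylidene-6-(prop-1-en-2-yl)cyclohexyl 3-methylbutanoate
Conditions: HF·pyridine, THF, 0 °C to rt
Reagents that add atoms: none
Why: Desilylation with weakly acidic fluoride is chosen over basic fluoride so that the C1 ester should not migrate to the freed C2 hydroxyl.

**Step 10**
Reactants: 11 (1S,2S,6S)-2-hydroxy-3-methylidene-6-(prop-1-en-2-yl)cyclohexyl 3-methylbutanoate
Product: 12 (1S,6S)-3-methylidene-2-oxo-6-(prop-1-en-2-yl)cyclohexyl 3-methylbutanoate
Conditions: Dess–Martin periodinane, NaHCO3, CH2Cl2, 0 °C to rt; short silica plug, used at once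
Reagents that add atoms: none
Why: Dess–Martin oxidation of the allylic alcohol gives the α-methylene ketone under neutral conditions that leave the ester and the C1 centre alone.

**Step 11**
Reactants: 12 (1S,6S)-3-methylidene-2-oxo-6-(prop-1-en-2-yl)cyclohexyl 3-methylbutanoate
Product: 13 (1S,6S)-3-methyl-2-oxo-6-(prop-1-en-2-yl)cyclohex-3-en-1-yl 3-methylbutanoate
Conditions: RhCl3·3H2O (cat.), EtOH, 70 °C
Reagents that add atoms: none
Why: Rhodium-hydride alkene isomerisation (hydrometalation, then β-hydride elimination) moves the exocyclic double bond to the more stable endocyclic conjugated position, and the enone should react through a rhodium enolate faster than the isolated isopropenyl alkene.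

**Step 12**
Reactants: 13 (1S,6S)-3-methyl-2-oxo-6-(prop-1-en-2-yl)cyclohex-3-en-1-yl 3-methylbutanoate
Product: 14 (1S,2S,6S)-2-hydroxy-3-methyl-6-(prop-1-en-2-yl)cyclohex-3-en-1-yl 3-methylbutanoate
Conditions: NaBH4, CeCl3·7H2O, MeOH, −78 °C
Reagents that add atoms: none
Why: Luche reduction is 1,2-selective, and axial hydride delivery anti to the axial C1 hydrogen should give the equatorial C2 hydroxyl, trans to the C1 ester and cis to the C6 substituent, as in the reduction of carvone to cis-carveol.

**Step 13**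
Reactants: 14 (1S,2S,6S)-2-hydroxy-3-methyl-6-(prop-1-en-2-yl)cyclohex-3-en-1-yl 3-methylbutanoate
Product: 15 (1S,2R,3R,4S,6S)-3,4-epoxy-2-hydroxy-3-methyl-6-(prop-1-en-2-yl)cyclohexyl 3-methylbutanoate
Conditions: VO(acac)2 (cat.), tBuOOH, CH2Cl2, 0 °C to rt
Reagents that add atoms: tert-butyl hydroperoxide, CC(C)(C)OO
Why: In this vanadium-catalysed hydroxyl-directed epoxidation the C2 alkoxide holds the metal peroxide on its own face of C3=C4, so the oxirane forms cis to the C2 hydroxyl and to the C6 substituent, while the remote isopropenyl alkene should react far more slowly.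

**Step 14**
Reactants: 15 (1S,2R,3R,4S,6S)-3,4-epoxy-2-hydroxy-3-methyl-6-(prop-1-en-2-yl)cyclohexyl 3-methylbutanoate
Product: 16 (1S,3S,4S,6S)-3,4-epoxy-3-methyl-2-oxo-6-(prop-1-en-2-yl)cyclohexyl 3-methylbutanoate
Conditions: Dess–Martin periodinane, NaHCO3, CH2Cl2, rt
Reagents that add atoms: none
Why: Dess–Martin oxidation returns C2 to the ketone after it has served as the directing group, and the mild conditions should leave the oxirane and the α-acyloxy centre intact.

**Step 15**
Reactants: 16 (1S,3S,4S,6S)-3,4-epoxy-3-methyl-2-oxo-6-(prop-1-en-2-yl)cyclohexyl 3-methylbutanoate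
Product: 17 (1S,3S,4S,6S)-3,4-epoxy-6-(3-hydroxyprop-1-en-2-yl)-3-methyl-2-oxocyclohexyl 3-methylbutanoate
Conditions: SeO2 (cat.), tBuOOH, salicylic acid (cat.), CH2Cl2, rt
Reagents that add atoms: tert-butyl hydroperoxide, CC(C)(C)OO
Why: Selenium dioxide allylic oxidation (ene reaction, then 2,3-sigmatropic shift) attacks the only electron-rich alkene and should take hydrogen from the methyl group in preference to the C6 methine, as with isopulegol and carvone.

**Step 16**
Reactants: 17 (1S,3S,4S,6S)-3,4-epoxy-6-(3-hydroxyprop-1-en-2-yl)-3-methyl-2-oxocyclohexyl 3-methylbutanoate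
Product: 18 (1S,3S,4S,6R)-3,4-epoxy-6-[(2S)-2-(hydroxymethyl)oxiran-2-yl]-3-methyl-2-oxocyclohexyl 3-methylbutanoate
Conditions: Ti(OiPr)4 (cat.), L-(+)-diethyl tartrate (cat.), tBuOOH, 4 Å MS, CH2Cl2, −20 °C
Reagents that add atoms: tert-butyl hydroperoxide, CC(C)(C)OO
Why: Sharpless asymmetric epoxidation of the 2-substituted allylic alcohol sets C7 under reagent control, the L-(+)-tartrate catalyst being expected to override the modest bias of C6 and to give the configuration that is 7R in the target.

**Step 17**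
Reactants: 18 (1S,3S,4S,6R)-3,4-epoxy-6-[(2S)-2-(hydroxymethyl)oxiran-2-yl]-3-methyl-2-oxocyclohexyl 3-methylbutanoate
Product: 19 (1S,3S,4S,6R)-3,4-epoxy-6-[(2R)-2-formyloxiran-2-yl]-3-methyl-2-oxocyclohexyl 3-methylbutanoate
Conditions: Dess–Martin periodinane, NaHCO3, CH2Cl2, 0 °C to rt
Reagents that add atoms: none
Why: Dess–Martin oxidation gives the epoxy aldehyde, whose quaternary C7 has no α-hydrogen and so cannot epimerise.

**Step 18**
Reactants: 20 2-methylbut-3-yn-2-ol
Product: 21 (E)-2-methyl-4-(tributylstannyl)but-3-en-2-ol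
Conditions: Bu3SnH, AIBN (cat.), neat, 80 °C
Reagents that add atoms: tributyltin hydride, CCCC[SnH](CCCC)CCCC
Why: Radical hydrostannation of the terminal alkyne places tin on the terminal carbon, and reversible stannyl radical addition should lead to the more stable E alkene.

**Step 19**
Reactants: 21 (E)-2-methyl-4-(tributylstannyl)but-3-en-2-ol
Product: 22 (E)-4-iodo-2-methylbut-3-en-2-ol
Conditions: I2, CH2Cl2, 0 °C
Reagents that add atoms: iodine, II
Why: Iododestannylation replaces tin by iodine with retention of the alkene geometry.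

**Step 20**
Reactants: 19 (1S,3S,4S,6R)-3,4-epoxy-6-[(2R)-2-formyloxiran-2-yl]-3-methyl-2-oxocyclohexyl 3-methylbutanoate; 22 (E)-4-iodo-2-methylbut-3-en-2-ol
Product: 24 (1S,3S,4S,6R)-6-{(2R)-2-[(E)-1,4-dihydroxy-4-methylpent-2-en-1-yl]oxiran-2-yl}-3,4-epoxy-3-methyl-2-oxocyclohexyl 3-methylbutanoate (C8 epimers), via alkenylchromium dichloride 23 (not isolated)
Conditions: CrCl2, NiCl2 (cat.), DMSO, rt
Reagents that add atoms: none
Why: In the Nozaki–Hiyama–Kishi reaction nickel catalysis converts the vinyl iodide into an alkenylchromium species that keeps the E geometry, tolerates the free tertiary hydroxyl and should add to the aldehyde in preference to the hindered ketone and the ester, the C8 configuration being of no consequence.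

**Step 21**
Reactants: 24 (1S,3S,4S,6R)-6-{(2R)-2-[(E)-1,4-dihydroxy-4-methylpent-2-en-1-yl]oxiran-2-yl}-3,4-epoxy-3-methyl-2-oxocyclohexyl 3-methylbutanoate (C8 epimers)
Product: 25 (1S,3S,4S,6R)-3,4-epoxy-6-{(2R)-2-[(E)-4-hydroxy-4-methylpent-2-enoyl]oxiran-2-yl}-3-methyl-2-oxocyclohexyl 3-methylbutanoate (CNP0292003.1)
Conditions: Dess–Martin periodinane, NaHCO3, CH2Cl2, 0 °C to rt
Reagents that add atoms: none
Why: Dess–Martin oxidation converts the secondary allylic C8 carbinol into the enone and removes the C8 epimer mixture, while the tertiary C11 alcohol cannot be oxidised.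

**Compound list**
1 | nerol, (2Z)-3,7-dimethylocta-2,6-dien-1-ol | CC(C)=CCC/C(C)=C\CO | starting material
2 | [(2R,3S)-3-methyl-3-(4-methylpent-3-en-1-yl)oxiran-2-yl]methanol | OC[C@H]1O[C@@]1(C)CCC=C(C)C | intermediate
3 | tert-butyldimethylsilyl ether of 2 | CC(C)(C)[Si](C)(C)OC[C@H]1O[C@@]1(C)CCC=C(C)C | intermediate
4 | (2S)-1-(tert-butyldimethylsilyloxy)-7-methyl-3-methylideneoct-6-en-2-ol | CC(C)(C)[Si](C)(C)OC[C@@H](O)C(=C)CCC=C(C)C | intermediate
5 | (2S)-1,2-bis(tert-butyldimethylsilyloxy)-7-methyl-3-methylideneoct-6-ene | CC(C)(C)[Si](C)(C)OC[C@@H](O[Si](C)(C)C(C)(C)C)C(=C)CCC=C(C)C | intermediate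
6 | (2S)-2-(tert-butyldimethylsilyloxy)-7-methyl-3-methylideneoct-6-en-1-ol | OC[C@@H](O[Si](C)(C)C(C)(C)C)C(=C)CCC=C(C)C | intermediate
7 | (2S)-2-(tert-butyldimethylsilyloxy)-7-methyl-3-methylideneoct-6-enal | O=C[C@@H](O[Si](C)(C)C(C)(C)C)C(=C)CCC=C(C)C | intermediate
8 | (1S,2S,6S)-2-(tert-butyldimethylsilyloxy)-3-methylidene-6-(prop-1-en-2-yl)cyclohexan-1-ol | O[C@@H]1[C@@H](O[Si](C)(C)C(C)(C)C)C(=C)CC[C@H]1C(C)=C | intermediate
9 | isovaleric anhydride | CC(C)CC(=O)OC(=O)CC(C)C | starting material
10 | (1S,2S,6S)-2-(tert-butyldimethylsilyloxy)-3-methylidene-6-(prop-1-en-2-yl)cyclohexyl 3-methylbutanoate | CC(C)CC(=O)O[C@@H]1[C@@H](O[Si](C)(C)C(C)(C)C)C(=C)CC[C@H]1C(C)=C | intermediate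
11 | (1S,2S,6S)-2-hydroxy-3-methylidene-6-(prop-1-en-2-yl)cyclohexyl 3-methylbutanoate | CC(C)CC(=O)O[C@@H]1[C@@H](O)C(=C)CC[C@H]1C(C)=C | intermediate
12 | (1S,6S)-3-methylidene-2-oxo-6-(prop-1-en-2-yl)cyclohexyl 3-methylbutanoate | CC(C)CC(=O)O[C@@H]1C(=O)C(=C)CC[C@H]1C(C)=C | intermediate
13 | (1S,6S)-3-methyl-2-oxo-6-(prop-1-en-2-yl)cyclohex-3-en-1-yl 3-methylbutanoate | CC(C)CC(=O)O[C@@H]1C(=O)C(C)=CC[C@H]1C(C)=C | intermediate
14 | (1S,2S,6S)-2-hydroxy-3-methyl-6-(prop-1-en-2-yl)cyclohex-3-en-1-yl 3-methylbutanoate | CC(C)CC(=O)O[C@@H]1[C@@H](O)C(C)=CC[C@H]1C(C)=C | intermediate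
15 | (1S,2R,3R,4S,6S)-3,4-epoxy-2-hydroxy-3-methyl-6-(prop-1-en-2-yl)cyclohexyl 3-methylbutanoate | CC(C)CC(=O)O[C@@H]1[C@@H](O)[C@@]2(C)O[C@H]2C[C@H]1C(C)=C | intermediate
16 | (1S,3S,4S,6S)-3,4-epoxy-3-methyl-2-oxo-6-(prop-1-en-2-yl)cyclohexyl 3-methylbutanoate | CC(C)CC(=O)O[C@@H]1C(=O)[C@@]2(C)O[C@H]2C[C@H]1C(C)=C | intermediate
17 | (1S,3S,4S,6S)-3,4-epoxy-6-(3-hydroxyprop-1-en-2-yl)-3-methyl-2-oxocyclohexyl 3-methylbutanoate | CC(C)CC(=O)O[C@@H]1C(=O)[C@@]2(C)O[C@H]2C[C@H]1C(=C)CO | intermediate
18 | (1S,3S,4S,6R)-3,4-epoxy-6-[(2S)-2-(hydroxymethyl)oxiran-2-yl]-3-methyl-2-oxocyclohexyl 3-methylbutanoate | CC(C)CC(=O)O[C@@H]1C(=O)[C@@]2(C)O[C@H]2C[C@H]1[C@]1(CO)CO1 | intermediate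
19 | (1S,3S,4S,6R)-3,4-epoxy-6-[(2R)-2-formyloxiran-2-yl]-3-methyl-2-oxocyclohexyl 3-methylbutanoate | CC(C)CC(=O)O[C@@H]1C(=O)[C@@]2(C)O[C@H]2C[C@H]1[C@]1(C=O)CO1 | intermediate
20 | 2-methylbut-3-yn-2-ol | CC(C)(O)C#C | starting material
21 | (E)-2-methyl-4-(tributylstannyl)but-3-en-2-ol | CCCC[Sn](CCCC)(CCCC)/C=C/C(C)(C)O | intermediate
22 | (E)-4-iodo-2-methylbut-3-en-2-ol | CC(C)(O)/C=C/I | intermediate
23 | (E)-(3-hydroxy-3-methylbut-1-en-1-yl)chromium dichloride, not isolated | CC(C)(O)/C=C/[Cr](Cl)Cl | intermediate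
24 | (1S,3S,4S,6R)-6-{(2R)-2-[(E)-1,4-dihydroxy-4-methylpent-2-en-1-yl]oxiran-2-yl}-3,4-epoxy-3-methyl-2-oxocyclohexyl 3-methylbutanoate, both C8 epimers | CC(C)CC(=O)O[C@@H]1C(=O)[C@@]2(C)O[C@H]2C[C@H]1[C@]1(C(O)/C=C/C(C)(C)O)CO1 | intermediate
25 | (1S,3S,4S,6R)-3,4-epoxy-6-{(2R)-2-[(E)-4-hydroxy-4-methylpent-2-enoyl]oxiran-2-yl}-3-methyl-2-oxocyclohexyl 3-methylbutanoate | CC(C)CC(=O)O[C@@H]1C(=O)[C@@]2(C)O[C@H]2C[C@H]1[C@]1(C(=O)/C=C/C(C)(C)O)CO1 | target

**Step count**
Total: 21 steps. Longest linear sequence: 19 steps (steps 1 to 17, then 20 and 21, from nerol); steps 18 and 19 make the side-chain fragment.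

**Steps most likely to fail**

Step 7. The ring may close in part through a chair with the aluminium-bound oxygen axial, which would give the wrong configuration at C1, and the sensitive aldehyde may isomerise before it cyclises. The fallback sets out from 7 and comes back at 8. The cyclisation is run as before and the mixture of 8 and its C1 epimer (1R,2S,6S)-2-(tert-butyldimethylsilyloxy)-3-methylidene-6-(prop-1-en-2-yl)cyclohexan-1-ol F1 is oxidised with Dess–Martin periodinane to (2S,6S)-2-(tert-butyldimethylsilyloxy)-3-methylidene-6-(prop-1-en-2-yl)cyclohexan-1-one F2. Reduction of F2 with NaBH4 and CeCl3·7H2O in MeOH at −78 °C should then deliver hydride axially and give the all-equatorial alcohol 8. C1 is thus set by a hydride reduction and no longer in the ene step.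

Step 11. The rhodium hydride may also move the isopropenyl double bond towards C6, or the exocyclic enone may dimerise before it isomerises. The fallback sets out from 12 and comes back at 13. Copper-hydride conjugate hydrosilylation ([(Ph3P)CuH]6 cat., PhMe2SiH, toluene), which should leave isolated alkenes alone, would give (1S,6S)-2-[dimethyl(phenyl)silyloxy]-3-methyl-6-(prop-1-en-2-yl)cyclohex-2-en-1-yl 3-methylbutanoate F3. Saegusa–Ito oxidation of this regiodefined silyl enol ether (Pd(OAc)2, MeCN, rt) should then place the double bond at C3=C4 and give 13.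

Step 20. Divalent chromium may reductively open the ring epoxy ketone or cleave the α-acyloxy ketone before the alkenylchromium adds, or the coupling at the hindered aldehyde may be slow. The fallback sets out from 19 and comes back at 25. Vinylmagnesium bromide (THF, −78 °C) should add to the aldehyde alone and give (1S,3S,4S,6R)-3,4-epoxy-6-[(2R)-2-(1-hydroxyprop-2-en-1-yl)oxiran-2-yl]-3-methyl-2-oxocyclohexyl 3-methylbutanoate F4. Dess–Martin oxidation would give (1S,3S,4S,6R)-3,4-epoxy-3-methyl-2-oxo-6-[(2R)-2-(prop-2-enoyl)oxiran-2-yl]cyclohexyl 3-methylbutanoate F5. Cross-metathesis of this vinyl ketone with commercial 2-methylbut-3-en-2-ol (second-generation Hoveyda–Grubbs catalyst, CH2Cl2, 40 °C) should form the E enone of 25 directly, so the C9=C10 bond is made by metathesis and no chromium is used.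

**Further compounds**
F1 | step 7 | (1R,2S,6S)-2-(tert-butyldimethylsilyloxy)-3-methylidene-6-(prop-1-en-2-yl)cyclohexan-1-ol | O[C@H]1[C@@H](O[Si](C)(C)C(C)(C)C)C(=C)CC[C@H]1C(C)=C
F2 | step 7 | (2S,6S)-2-(tert-butyldimethylsilyloxy)-3-methylidene-6-(prop-1-en-2-yl)cyclohexan-1-one | O=C1[C@@H](O[Si](C)(C)C(C)(C)C)C(=C)CC[C@H]1C(C)=C
F3 | step 11 | (1S,6S)-2-[dimethyl(phenyl)silyloxy]-3-methyl-6-(prop-1-en-2-yl)cyclohex-2-en-1-yl 3-methylbutanoate | CC(C)CC(=O)O[C@@H]1C(O[Si](C)(C)c2ccccc2)=C(C)CC[C@H]1C(C)=C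
F4 | step 20 | (1S,3S,4S,6R)-3,4-epoxy-6-[(2R)-2-(1-hydroxyprop-2-en-1-yl)oxiran-2-yl]-3-methyl-2-oxocyclohexyl 3-methylbutanoate | CC(C)CC(=O)O[C@@H]1C(=O)[C@@]2(C)O[C@H]2C[C@H]1[C@]1(C(O)C=C)CO1
F5 | step 20 | (1S,3S,4S,6R)-3,4-epoxy-3-methyl-2-oxo-6-[(2R)-2-(prop-2-enoyl)oxiran-2-yl]cyclohexyl 3-methylbutanoate | CC(C)CC(=O)O[C@@H]1C(=O)[C@@]2(C)O[C@H]2C[C@H]1[C@]1(C(=O)C=C)CO1
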